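The route rests on cutting the side chain (numbered from OCH2 = C1') between the allylic methylene C8' and the carbinol carbon C9'. The syn C9'/C10' diol next to the tertiary carbinol C11' is D-tartaric acid in disguise. C2 and C3 become C9' and C10', one carboxyl carbon becomes C11', and the other leaves as CO2. The key step is a nickel-catalysed reductive decarboxylative allylation. It joins the complete coumarin-bearing (E)-allylic carbonate, whose C6'=C7' alkene makes C8' a pi-allyl terminus, to the C9' radical of an N-hydroxyphthalimide ester. In one operation it forms C8'–C9', keeps the E-alkene and sets C9' trans to C10' on a temporary 1,3-dioxolane ring, whatever the precursor's configuration there.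

Key step: step 6

Remark: primed locants refer to the C15 side chain (C1' = OCH2, C8' = allylic CH2, C9' and C10' = secondary carbinols, C11' = tertiary carbinol). Unprimed locants refer to the coumarin. Compounds 1, 2, 6 and 9 are taken as commercial.

Step 1
Reactants: 1 5,7-dihydroxycoumarin; 2 geraniol
Product: 3 7-geranyloxy-5-hydroxycoumarin (7-{[(2E)-3,7-dimethylocta-2,6-dien-1-yl]oxy}-5-hydroxy-2H-chromen-2-one)
Conditions: PPh3, DIAD, THF, 0 °C to rt (1 in slight excess)
Reagents that add atoms: none
Why: The Mitsunobu etherification should take the more acidic, unhindered 7-OH (para to C4a and so conjugated with the lactone carbonyl) rather than the 5-OH crowded by the peri C4–H, and SN2 attack on the primary allylic oxyphosphonium salt keeps the 2'E geometry.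

Step 2
Reactants: 3 7-geranyloxy-5-hydroxycoumarin
Product: 4 5-hydroxy-7-{[(2E,6E)-8-hydroxy-3,7-dimethylocta-2,6-dien-1-yl]oxy}-2H-chromen-2-one
Conditions: SeO2 (cat.), t-BuOOH, salicylic acid (cat.), CH2Cl2, 0 °C to rt
Reagents that add atoms: tert-butyl hydroperoxide, CC(C)(C)OO (terminal source of the new oxygen, passed on through SeO2, O=[Se]=O)
Why: The Riley-type allylic oxidation (ene reaction, then [2,3]-sigmatropic shift) attacks the more electron-rich terminal C6'=C7' alkene and oxidises the methyl group trans to the chain, which gives the 6'E alcohol, while the C2'=C3' alkene is deactivated by its allylic aryloxy group.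

Step 3
Reactants: 4 8'-alcohol
Product: 5 bis(methyl carbonate) of 4 (methyl carbonates on O5 of the coumarin and on O8' of the 2'E,6'E side chain)
Conditions: ClCO2Me, pyridine, CH2Cl2, 0 °C
Reagents that add atoms: methyl chloroformate, COC(=O)Cl
Why: O-acylation with a chloroformate turns the allylic alcohol into the leaving group of the key step and masks the acidic phenol in the same operation.

Step 4
Reactants: 6 dimethyl (4S,5S)-2,2-dimethyl-1,3-dioxolane-4,5-dicarboxylate (dimethyl 2,3-O-isopropylidene-D-tartrate)
Product: 7 (4S,5S)-5-(methoxycarbonyl)-2,2-dimethyl-1,3-dioxolane-4-carboxylic acid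
Conditions: KOH (1 equiv), MeOH, 0 °C to rt; then aq. HCl to pH 2–3
Reagents that add atoms: potassium hydroxide, [K+].[OH-]
Why: In this monosaponification of a C2-symmetric diester the two ester groups are equivalent, so only one monoacid can form, and the first carboxylate slows the second hydrolysis without touching the stereocentres.

Step 5
Reactants: 7 monoacid monoester
Product: 8 (4S,5S)-5-(2-hydroxypropan-2-yl)-2,2-dimethyl-1,3-dioxolane-4-carboxylic acid
Conditions: MeMgBr (4 equiv), THF, 0 °C to rt; then aq. HCl to pH 3, 0 °C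
Reagents that add atoms: methylmagnesium bromide, C[Mg]Br
Why: Double Grignard addition to the ester builds the future C11' carbinol while the acid is shielded in the flask as its magnesium carboxylate, and the future C10' keeps its configuration because addition outruns enolisation.

Step 6
Reactants: 8 hydroxy acid; 9 N-hydroxyphthalimide; 5 bis(methyl carbonate)
Product: 11 7-{[(2E,6E)-8-[(4R,5S)-5-(2-hydroxypropan-2-yl)-2,2-dimethyl-1,3-dioxolan-4-yl]-3,7-dimethylocta-2,6-dien-1-yl]oxy}-2-oxo-2H-chromen-5-yl methyl carbonate, via redox-active ester 10 (not isolated)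
Conditions: 8, 9 (each 1.8 equiv), DIC, DMAP (cat.), CH2Cl2, rt; solvent changed to DMA; then 5, NiBr2(dme) (10 mol %), 4,4'-di-tert-butyl-2,2'-bipyridine (15 mol %), Zn dust, MgCl2, rt
Reagents that add atoms: none
Why: Proposed new method: zerovalent nickel (from NiBr2(dme), the bipyridine and Zn) should ionise only the allylic methyl carbonate at C8' of 5 to a syn-configured pi-allyl complex of divalent nickel, while monovalent nickel passes one electron to the phthalimide ester 10, which loses phthalimide anion and CO2 to give the C9' 1,3-dioxolan-4-yl radical; the allyl complex captures this radical, and the resulting trivalent nickel reductively eliminates at the unsubstituted terminus C8', with Zn closing the cycle. The closest known reaction types are the nickel-catalysed reductive allylation of alkyl halides with allylic carbonates or acetates and the decarboxylative cross-electrophile coupling of N-hydroxyphthalimide esters; what is new is their merger for an alpha-oxygenated ester, a radical being the only safe reactive form of C9' because a C9' anion would expel the C10' oxygen. No ring is closed. The only new stereocentre, C9', is set by the dioxolane ring: the flattened radical is approached anti to the bulky C(CH3)2OH group on C10', which gives the trans-4,5-disubstituted ring (9'R next to the untouched 10'S) whatever the configuration of that carbon in 8 or 10, as is known for tartrate-derived dioxolanyl radicals. Regio- and E-selectivity rest on the allyl unit, because C8' is a CH2 terminus whereas C6' is secondary, and syn/anti exchange would need a sigma bond from nickel to that secondary carbon. Chemoselectivity rests on leaving groups and rates: the allylic carbonate ionises irreversibly with loss of CO2, the C1' aryl ether and the aryl carbonate are poorer substrates for nickel, and capture of the radical by nickel should outrun its addition to the donor-substituted, 1,2-disubstituted C3=C4 bond of the coumarin.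

Step 7
Reactants: 11 coupled carbonate acetonide
Product: 13 CNP0174708.4 (5-hydroxy-7-{[(2E,6E,9R,10S)-9,10,11-trihydroxy-3,7,11-trimethyldodeca-2,6-dien-1-yl]oxy}-2H-chromen-2-one), via phenol acetonide 12 (not isolated)
Conditions: K2CO3 (2 equiv), MeOH, 0 °C; then 1 M aq. HCl to pH 1, rt
Reagents that add atoms: none
Why: Transesterification of the aryl carbonate followed by acid-catalysed acetal hydrolysis frees the phenol and the syn diol without breaking a C–O bond at C9' or C10', so both configurations are retained, and the acid stage recloses any lactone opened by base.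

Compound list
1 | 5,7-dihydroxycoumarin | Oc1cc(O)c2ccc(=O)oc2c1 | starting material
2 | geraniol, (2E)-3,7-dimethylocta-2,6-dien-1-ol | C/C(=C\CO)CCC=C(C)C | starting material
3 | 7-geranyloxy-5-hydroxycoumarin | C/C(=C\COc1cc(O)c2ccc(=O)oc2c1)CCC=C(C)C | intermediate
4 | 5-hydroxy-7-{[(2E,6E)-8-hydroxy-3,7-dimethylocta-2,6-dien-1-yl]oxy}-2H-chromen-2-one | C/C(=C\COc1cc(O)c2ccc(=O)oc2c1)CC/C=C(\C)CO | intermediate
5 | bis(methyl carbonate) of 4 (O5 and O8') | C/C(=C\COc1cc(OC(=O)OC)c2ccc(=O)oc2c1)CC/C=C(\C)COC(=O)OC | intermediate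
6 | dimethyl (4S,5S)-2,2-dimethyl-1,3-dioxolane-4,5-dicarboxylate | COC(=O)[C@H]1OC(C)(C)O[C@@H]1C(=O)OC | starting material
7 | (4S,5S)-5-(methoxycarbonyl)-2,2-dimethyl-1,3-dioxolane-4-carboxylic acid | OC(=O)[C@H]1OC(C)(C)O[C@@H]1C(=O)OC | intermediate
8 | (4S,5S)-5-(2-hydroxypropan-2-yl)-2,2-dimethyl-1,3-dioxolane-4-carboxylic acid | OC(=O)[C@H]1OC(C)(C)O[C@@H]1C(C)(C)O | intermediate
9 | N-hydroxyphthalimide | O=C1c2ccccc2C(=O)N1O | starting material
10 | 1,3-dioxoisoindolin-2-yl (4S,5S)-5-(2-hydroxypropan-2-yl)-2,2-dimethyl-1,3-dioxolane-4-carboxylate | O=C(ON1C(=O)c2ccccc2C1=O)[C@H]1OC(C)(C)O[C@@H]1C(C)(C)O | intermediate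
11 | 7-{[(2E,6E)-8-[(4R,5S)-5-(2-hydroxypropan-2-yl)-2,2-dimethyl-1,3-dioxolan-4-yl]-3,7-dimethylocta-2,6-dien-1-yl]oxy}-2-oxo-2H-chromen-5-yl methyl carbonate | C/C(=C\COc1cc(OC(=O)OC)c2ccc(=O)oc2c1)CC/C=C(\C)C[C@H]1OC(C)(C)O[C@@H]1C(C)(C)O | intermediate
12 | 5-hydroxy-7-{[(2E,6E)-8-[(4R,5S)-5-(2-hydroxypropan-2-yl)-2,2-dimethyl-1,3-dioxolan-4-yl]-3,7-dimethylocta-2,6-dien-1-yl]oxy}-2H-chromen-2-one | C/C(=C\COc1cc(O)c2ccc(=O)oc2c1)CC/C=C(\C)C[C@H]1OC(C)(C)O[C@@H]1C(C)(C)O | intermediate
13 | CNP0174708.4, 5-hydroxy-7-{[(2E,6E,9R,10S)-9,10,11-trihydroxy-3,7,11-trimethyldodeca-2,6-dien-1-yl]oxy}-2H-chromen-2-one | C/C(=C\COc1cc(O)c2ccc(=O)oc2c1)CC/C=C(\C)C[C@@H](O)[C@H](O)C(C)(C)O | target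

Total step count: 7
Longest linear sequence: 5 steps (1, 2, 3, 6, 7). The tartrate branch contributes steps 4 and 5.

Steps most likely to fail

Step 6.
- What may go wrong: reductive homocoupling of the allyl unit; hydrogen abstraction by the C9' radical before nickel captures it; slow ionisation of the C1' aryl ether; N-allylation of the liberated phthalimide anion.
- Fallback, from 2 back to 12, all known chemistry. The C8'–C9' bond is made by homologation of an allylboronic ester with a lithiated epoxide (1,2-metallate shift), and the coumarin is attached afterwards. Geraniol 2 is silylated (TBSCl, imidazole) to geranyl TBS ether F1. This is oxidised under the conditions of step 2 to the 8-hydroxy TBS ether F2 and borylated (bis(pinacolato)diboron, Pd(MeCN)4(BF4)2 cat., DMSO/MeOH) to the (E)-allylboronic ester F3. Purchased methyl (S)-glycidate and MeMgBr give (S)-2-(oxiran-2-yl)propan-2-ol F4, which is protected (TESOTf, 2,6-lutidine) as the epoxide TES ether F5. Lithium 2,2,6,6-tetramethylpiperidide metallates F5 at the CH2 position trans to the side chain in the presence of F3. TESOTf then triggers migration of the allyl group from boron to C9', with inversion and opening of the epoxide, to the beta-silyloxy boronic ester F6. This is oxidised in the same flask (NaOH, H2O2, retention) to the syn-configured 9-alcohol F7. TBAF gives the tetraol F8, and 2,2-dimethoxypropane with PPTS gives the 9,10-acetonide alcohol F9. A Mitsunobu reaction of F9 with 1, as in step 1, gives 12, which is taken through the acid stage of step 7.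

Step 1.
- What may go wrong: insufficient discrimination between the 5- and 7-hydroxyl groups, and double etherification.
- Fallback, from 2 back to 3. The pyranone ring is built after the ether, so the regiochemical question cannot arise. Purchased 2,4,6-trihydroxybenzaldehyde is etherified with 2 (PPh3, DIAD) at its only hydroxyl group that is not hydrogen-bonded to the aldehyde, giving 4-geranyloxy-2,6-dihydroxybenzaldehyde F10. A Wittig reaction with Ph3P=CHCO2Et gives the (E)-cinnamate F11. Irradiation at 365 nm isomerises the cinnamate double bond to Z, and either of the two equivalent ortho hydroxyl groups then lactonises to 3.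

Step 2.
- What may go wrong: stalling at partial conversion, over-oxidation to the aldehyde level, or oxidative damage to the free phenol.
- Fallback, from 3 back to 4. The terminal alkene is degraded and rebuilt. m-CPBA epoxidises the more electron-rich C6'=C7' bond to the racemic 6',7'-epoxide F12. H5IO6 cleaves it to the C6' aldehyde F13. A Wittig reaction with Ph3P=C(CH3)CHO gives the (E)-enal F14, and a Luche reduction (NaBH4, CeCl3·7H2O, MeOH, 0 °C) gives 4.

Further compounds
F1 | step 6 | geranyl TBS ether | C/C(=C\CO[Si](C)(C)C(C)(C)C)CCC=C(C)C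
F2 | step 6 | (2E,6E)-8-(tert-butyldimethylsilyloxy)-2,6-dimethylocta-2,6-dien-1-ol | C/C(=C\CO[Si](C)(C)C(C)(C)C)CC/C=C(\C)CO
F3 | step 6 | (2E,6E)-allylboronic acid pinacol ester of F2 (Bpin in place of OH) | C/C(=C\CO[Si](C)(C)C(C)(C)C)CC/C=C(\C)CB1OC(C)(C)C(C)(C)O1
F4 | step 6 | (S)-2-(oxiran-2-yl)propan-2-ol | CC(C)(O)[C@@H]1CO1
F5 | step 6 | triethylsilyl ether of F4 | CC[Si](CC)(CC)OC(C)(C)[C@@H]1CO1
F6 | step 6 | beta-silyloxy boronic ester (Bpin on C9, OTES on C10 and C11, OTBS on C1) | C/C(=C\CO[Si](C)(C)C(C)(C)C)CC/C=C(\C)C[C@@H](B1OC(C)(C)C(C)(C)O1)[C@H](O[Si](CC)(CC)CC)C(C)(C)O[Si](CC)(CC)CC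
F7 | step 6 | (9R,10S)-9-alcohol (OTES on C10 and C11, OTBS on C1) | C/C(=C\CO[Si](C)(C)C(C)(C)C)CC/C=C(\C)C[C@@H](O)[C@H](O[Si](CC)(CC)CC)C(C)(C)O[Si](CC)(CC)CC
F8 | step 6 | (2E,6E,9R,10S)-3,7,11-trimethyldodeca-2,6-diene-1,9,10,11-tetraol | C/C(=C\CO)CC/C=C(\C)C[C@@H](O)[C@H](O)C(C)(C)O
F9 | step 6 | 9,10-acetonide of F8 | C/C(=C\CO)CC/C=C(\C)C[C@H]1OC(C)(C)O[C@@H]1C(C)(C)O
F10 | step 1 | 4-geranyloxy-2,6-dihydroxybenzaldehyde | C/C(=C\COc1cc(O)c(C=O)c(O)c1)CCC=C(C)C
F11 | step 1 | ethyl (E)-3-[4-geranyloxy-2,6-dihydroxyphenyl]acrylate | C/C(=C\COc1cc(O)c(/C=C/C(=O)OCC)c(O)c1)CCC=C(C)C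
F12 | step 2 | racemic 6',7'-epoxide of 3 | C/C(=C\COc1cc(O)c2ccc(=O)oc2c1)CCC1OC1(C)C
F13 | step 2 | (E)-6-[(5-hydroxy-2-oxo-2H-chromen-7-yl)oxy]-4-methylhex-4-enal | C/C(=C\COc1cc(O)c2ccc(=O)oc2c1)CCC=O
F14 | step 2 | (2E,6E)-8-[(5-hydroxy-2-oxo-2H-chromen-7-yl)oxy]-2,6-dimethylocta-2,6-dienal | C/C(=C\COc1cc(O)c2ccc(=O)oc2c1)CC/C=C(\C)C=O
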